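The numbers in the tables come from a simulation from invented constants.

If you want to know where the west flask stops, watch the sum of the two products, not either one.

| flask | left-handed substrate | right-handed substrate | coupling partner | free catalyst | remark | time |
|---|---|---|---|---|---|---|
| west | 20 mM | 20 mM | 1.1 equiv | 0.071 mol% | the very flask that is asked about, followed so far |  |
| north-east | 10 mM | 10 mM | 1.1 equiv | 0.071 mol% | run made earlier |  |
| flask | 20 mM | 20 mM | 1.10 equiv | 0.071 mol% |  | 10 d |

| run | time / d | left-handed product / % | right-handed product / % | left-handed substrate / % |
|---|---|---|---|---|
| west | 0.250 | 6.0 | 10.8 | 44.1 |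
| west | 0.833 | 12.8 | 17.0 | 41.2 |
| west | 1.25 | 14.9 | 18.9 | 40.9 |
| west | 2.00 | 15.1 | 16.9 | 41.9 |
| west | 3.00 | 17.1 | 16.1 | 41.1 |
| north-east | 0.833 | 6.4 | 11.1 | 46.8 |
| north-east | 2.50 | 10.5 | 11.4 | 45.8 |
| north-east | 5.00 | 10.1 | 10.3 | 44.9 |
| north-east | 8.00 | 10.4 | 10.4 | 45.2 |
| north-east | 10.0 | 10.8 | 10.4 | 45.1 |

(standard deviation of a reading: 0.5 percentage points)

1. excess of left-handed product over right-handed product in the product at 25 h
2. excess of left-handed product over right-handed product in the product at 10 d
3. part of the left-handed substrate and right-handed substrate charged together that has reacted at 10 d

- free catalyst is single-handed; left-handed substrate and right-handed substrate are mirror images of each other, charged as a racemate, each of them at the stated concentration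
- an excess is below zero if the other one leads

In the west run that sum stays flat from 1.25 d on, at 33.0% of the two substrates charged. Substrate is still there: the left-handed one reads 41.1% at 3.00 d. The coupling partner charged has room for 55.0% of the substrates, and the plateau read in the west run lies below that room, at 60.0% of it. Call this the partner yield, the part of the charged coupling partner that stands as product on the plateau.

There is a second way to the same number. The north-east plateau, 21.1%, gives a partner yield of 38.3%. Suppose the coupling partner divides between coupling, which grows with the charge, and a loss of its own, which does not. The west flask has twice the charge of the north-east flask, so on this supposition the odds of coupling double. That predicts 30.5% reacted in the west flask.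

The two ways part by 2.5 percentage points, against a scatter of 0.5 points on a reading. The second carries an assumed split over from another flask, while the first is read on this one. So I trust the first. The west readings end at 3.00 d, but the north-east sum still reads flat at 10.0 d, so I commit to 33.0% reacted at 10 d in the west flask.

The forecast gives an excess of −14% at 25 h and 0.3% at 10 d, and 32.8% reacted, the last on the ground that “A higher plateau at higher concentration is what a bimolecular equilibrium gives”.

The flask gives an excess of −15.8% at 25 h and 0% at 10 d, and 32.6% reacted.

    free catalyst + left-handed substrate ⇌ catalyst intermediate A (K = 21.0 /M, k = 44400 /M/h)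
    free catalyst + right-handed substrate ⇌ catalyst intermediate B (K = 764 /M, k = 12900 /M/h)
    coupling partner + catalyst intermediate A → free catalyst + left-handed product (k = 17200 /M/h)
    coupling partner + catalyst intermediate B → free catalyst + right-handed product (k = 5880 /M/h)
    free catalyst → spent catalyst (k = 0.0150 /h)
    left-handed product ⇌ right-handed product (k = 0.0337 /h)
    coupling partner → decomposed reagent (k = 0.0512 /h)

At 10.0 d the coupling partner, the limiting reagent, stands at 0%, with 8.97 mM of decomposed reagent beside it. The result puts the partner yield at 59.3%.

Now take a flask like the west one but with 0.660 equiv of coupling partner. The partner yield of 60.0% predicts 19.8% reacted, and the simulation gives 19.9%.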